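**Assumption:** the SMILES is taken literally, so the target is (1R,3S,4S,13S,14R) and both ring alkenes are Z (C6/C9 cis, C10/C13 cis).

**Numbering (cembrane):** C1 = ring CH bearing C15(=C17H2)–C16(=O). C2 = ring CH2. C3 = CHOH. C4 = C(CH3)OAc. Ring alkenes are C7=C8 and C11=C12. C13 = CHOAc. C14 = lactone CH–O.

## Retrosynthetic overview
1. The 14-membered ring is closed last at C1–C2, the bond the cembrene cyclase makes. C2 adds to the C1=C15 π bond and the double bond moves to C15=C17 (a one-electron SH2′ version).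
2. C3–OH and C4–OAc come from acetate opening, with inversion at C4, of the (3S,4R)-epoxide of a 3Z allylic alcohol. The epoxide is set by Sharpless epoxidation on the open chain.
3. C13, C14 and the fourth isoprene unit come from an anti-selective vinylogous Mukaiyama aldol of a Z-enal with a C5 silyloxyfuran.
4. The all-Z C2–C13 chain comes from two hydroboration/Suzuki couplings of three small Z building blocks.
5. Ring order: the γ-lactone ring is carried in from α-methylene-γ-butyrolactone, and the macrocycle is the only ring formed (final step).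

## Route

Step 1
Reactants: 1 prop-2-yn-1-ol
Product: 3 (Z)-3-iodo-2-methylprop-2-en-1-ol, via alkenylmagnesium chelate 2 (not isolated)
Conditions: MeMgBr (2.5 equiv), CuI (10 mol %), THF, −10 °C to rt; then I2, −20 °C
Reagents that add atoms: methylmagnesium bromide C[Mg]Br; iodine II
Why: Copper-catalysed anti-carbomagnesiation of the propargylic alkoxide (Duboudin–Jousseaume reaction) holds Mg cis to CH2O in a five-membered chelate, and iodinolysis with retention gives the Z iodide that later fixes C10/C13 cis.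

Step 2
Reactants: 3 (Z)-3-iodo-2-methylprop-2-en-1-ol
Product: 5 (Z)-1-iodo-2-methylbuta-1,3-diene, via Z-iodoenal 4 (not isolated)
Conditions: MnO2 (10 equiv), MePPh3Br, MTBD, 4 Å MS, THF, 40 °C, dark
Reagents that add atoms: methyltriphenylphosphonium bromide C[P+](c1ccccc1)(c1ccccc1)c1ccccc1.[Br-]
Why: Tandem allylic oxidation/Wittig methylenation consumes the configurationally labile Z-iodoenal as it forms, so the iodine/vinyl cis geometry (later C6/C9 cis) is kept.

Step 3
Reactants: 6 (Z)-3-methylpent-2-en-4-yn-1-ol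
Product: 7 (Z)-tert-butyl(dimethyl)[(3-methylpent-2-en-4-yn-1-yl)oxy]silane
Conditions: TBSCl, imidazole, CH2Cl2, 0 °C to rt
Reagents that add atoms: tert-butyldimethylsilyl chloride CC(C)(C)[Si](C)(C)Cl
Why: Standard silylation masks the C2 hydroxyl so that it can be told apart from the C13 hydroxyl later.

Step 4
Reactants: 7 (Z)-tert-butyl(dimethyl)[(3-methylpent-2-en-4-yn-1-yl)oxy]silane
Product: 8 (Z)-tert-butyl(dimethyl)[(3-methylpenta-2,4-dien-1-yl)oxy]silane
Conditions: H2 (1 atm, 1.0 equiv), Pd/CaCO3 poisoned with Pb(OAc)2, quinoline, hexane, 0 °C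
Reagents that add atoms: none
Why: Lindlar semi-hydrogenation stops at the terminal vinyl group and leaves the trisubstituted Z alkene (later C3=C4) untouched.

Step 5
Reactants: 8 (Z)-tert-butyl(dimethyl)[(3-methylpenta-2,4-dien-1-yl)oxy]silane; 5 (Z)-1-iodo-2-methylbuta-1,3-diene
Product: 10 (2Z,6Z)-tert-butyl[(3,7-dimethylnona-2,6,8-trien-1-yl)oxy]dimethylsilane, via B-alkyl-9-BBN 9 (not isolated)
Conditions: 9-BBN-H (1.0 equiv), THF, 0 °C to rt; then 5, PdCl2(dppf) (5 mol %), AsPh3, Cs2CO3, DMF/H2O, rt
Reagents that add atoms: 9-borabicyclo[3.3.1]nonane B1C2CCCC1CCC2 (boron stays only in 9)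
Why: 9-BBN adds only to the monosubstituted alkene terminus, and the B-alkyl Suzuki–Miyaura coupling keeps the alkenyl iodide geometry, giving the 7Z alkene.

Step 6
Reactants: 10 (2Z,6Z)-tert-butyl[(3,7-dimethylnona-2,6,8-trien-1-yl)oxy]dimethylsilane; 3 (Z)-3-iodo-2-methylprop-2-en-1-ol
Product: 12 (2Z,6Z,10Z)-12-[(tert-butyldimethylsilyl)oxy]-2,6,10-trimethyldodeca-2,6,10-trien-1-ol, via B-alkyl-9-BBN 11 (not isolated)
Conditions: 9-BBN-H (1.0 equiv), THF, 0 °C to rt; then 3, PdCl2(dppf) (5 mol %), AsPh3, Cs2CO3, DMF/H2O, rt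
Reagents that add atoms: 9-borabicyclo[3.3.1]nonane B1C2CCCC1CCC2 (boron stays only in 11)
Why: A second chemoselective hydroboration/B-alkyl Suzuki–Miyaura coupling, again with retention at the iodide, installs the 11Z alkene and the free C13 alcohol.

Step 7
Reactants: 12 (2Z,6Z,10Z)-12-[(tert-butyldimethylsilyl)oxy]-2,6,10-trimethyldodeca-2,6,10-trien-1-ol
Product: 13 (2Z,6Z,10Z)-12-[(tert-butyldimethylsilyl)oxy]-2,6,10-trimethyldodeca-2,6,10-trienal
Conditions: MnO2 (20 equiv), CH2Cl2, rt, dark; used at once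
Reagents that add atoms: none
Why: Neutral heterogeneous allylic oxidation gives the Z-enal without acid or base that would isomerise it to E.

Step 8
Reactants: 14 α-methylene-γ-butyrolactone
Product: 16 3-(bromomethyl)furan-2(5H)-one, via dibromolactone 15 (not isolated)
Conditions: Br2, CH2Cl2, 0 °C; then Et3N, 0 °C to rt
Reagents that add atoms: bromine BrBr
Why: Bromine addition followed by E2 loss of HBr toward the ring CH2 gives the conjugated butenolide that carries the allylic bromide at C17.

Step 9
Reactants: 16 3-(bromomethyl)furan-2(5H)-one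
Product: 17 3-[(phenylsulfonyl)methyl]furan-2(5H)-one
Conditions: PhSO2Na, DMF, rt
Reagents that add atoms: sodium benzenesulfinate [Na+].[O-]S(=O)c1ccccc1
Why: S-alkylation of the sulfinate (SN2) turns the labile allylic bromide into a robust allyl sulfone, the radical leaving group for the ring closure.

Step 10
Reactants: 17 3-[(phenylsulfonyl)methyl]furan-2(5H)-one
Product: 18 tert-butyl(dimethyl)({3-[(phenylsulfonyl)methyl]furan-2-yl}oxy)silane
Conditions: TBSOTf, Et3N, CH2Cl2, 0 °C
Reagents that add atoms: tert-butyldimethylsilyl triflate CC(C)(C)[Si](C)(C)OS(=O)(=O)C(F)(F)F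
Why: Soft enolisation removes the γ-proton because this gives the aromatic 2-silyloxyfuran.

Step 11
Reactants: 13 (2Z,6Z,10Z)-12-[(tert-butyldimethylsilyl)oxy]-2,6,10-trimethyldodeca-2,6,10-trienal; 18 tert-butyl(dimethyl)({3-[(phenylsulfonyl)methyl]furan-2-yl}oxy)silane
Product: 20 (13S,14R)-anti aldol (C13 carbinol on the γ-carbon C14 of the α-(phenylsulfonylmethyl)butenolide), via trichlorosilyl aldolate 19 (not isolated)
Conditions: SiCl4 (1.2 equiv), binaphthyldiamine-derived (R,R)-bisphosphoramide (5 mol %; the antipode gives ent-20), iPr2NEt (10 mol %), CH2Cl2, −78 °C; aq. NaHCO3/KF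
Reagents that add atoms: silicon tetrachloride Cl[Si](Cl)(Cl)Cl (silicon and chlorine stay only in 19)
Why: The Lewis-base-activated vinylogous Mukaiyama aldol reaction works well with enals. It attacks through the furan γ-carbon, is anti-selective, and the chiral phosphoramide-bound silicon cation selects the aldehyde face, so C13 (S) and C14 (R) are set together.

Step 12
Reactants: 20 (13S,14R)-anti aldol
Product: 21 13-O-acetate of 20
Conditions: Ac2O, pyridine, CH2Cl2, 0 °C (no DMAP)
Reagents that add atoms: acetic anhydride CC(=O)OC(C)=O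
Why: Mild acetylation installs the C13 acetate without deprotonating C14–H, which would trigger loss of acetate to the ylidene butenolide.

Step 13
Reactants: 21 13-O-acetate of 20
Product: 22 3Z allylic alcohol (free C2–OH)
Conditions: HF·pyridine, THF/pyridine, 0 °C
Reagents that add atoms: none
Why: Buffered fluoride desilylation is non-basic, so the acetate, sulfone and butenolide survive.

Step 14
Reactants: 22 3Z allylic alcohol
Product: 23 (3S,4R)-3,4-epoxy alcohol
Conditions: Ti(OiPr)4 (15 mol %), L-(+)-diethyl tartrate (18 mol %), tBuOOH (2 equiv), 4 Å MS, CH2Cl2, −20 °C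
Reagents that add atoms: tert-butyl hydroperoxide CC(C)(C)OO
Why: Sharpless asymmetric epoxidation oxidises only the alkene next to the free allylic OH. With the L-(+)-tartrate a nerol-type Z alcohol gives the (3S,4R) cis-type epoxide, while the other two alkenes and the electron-poor butenolide stay intact.

Step 15
Reactants: 23 (3S,4R)-3,4-epoxy alcohol
Product: 24 (3S,4S)-2,3-dihydroxy-4-acetate
Conditions: Ti(OiPr)4 (1.5 equiv), AcOH (4 equiv), CH2Cl2, 0 °C to rt
Reagents that add atoms: acetic acid CC(=O)O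
Why: In the titanium-chelated epoxy alcohol (Caron–Sharpless opening) acetate attacks the distal tertiary carbon C4 from the back. C4 therefore inverts from R to S and C3–O is retained, giving the hydroxy acetate pattern of the target.

Step 16
Reactants: 24 (3S,4S)-2,3-dihydroxy-4-acetate
Product: 25 C2 iodide (iodohydrin; same arrangement at C3 and C4, C3 now reads R only because iodine changes the priorities)
Conditions: PPh3 (1.1 equiv), imidazole (1.5 equiv), I2 (1.05 equiv), CH2Cl2, −20 °C
Reagents that add atoms: iodine II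
Why: Appel-type (Garegg) iodination with one equivalent at low temperature takes only the primary hydroxyl and touches no stereocentre.

Step 17
Reactants: 25 C2 iodide
Product: 26 target CNP0127975.1
Conditions: Et3B (5 equiv, syringe pump), air, Yb(OTf)3 (1.0 equiv), CH2Cl2/THF, 0.002 M, −40 °C; pH 7 buffer
Reagents that add atoms: none
Why: Proposed new method: an ethyl radical from Et3B/O2 abstracts iodine from 25, the nucleophilic primary C2 radical adds to C1 of the Yb-activated butenolide on the face anti to the C14 side chain (sets 1R, trans lactone), and the C15 radical expels PhSO2•, moving the double bond to C15=C17, while PhSO2• frees a new ethyl radical from Et3B; this SH2′ copy of the cyclase event (C2 attacks the C1=C15 π bond, C17 loses a group) merges two known reaction types, radical allyl transfer to 2-(sulfonylmethyl)acrylates and 14-membered radical macrocyclisation onto activated alkenes, and Yb(OTf)3 is meant to bind the hydroxy acetate head and the lactone carbonyl together so that closure outruns 6-exo attack on C7=C8.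

## Compound list
1 | prop-2-yn-1-ol | C#CCO | starting material
2 | 4-methyl-2,5-dihydro-1,2-oxamagnesole (alkenylmagnesium alkoxide chelate) | CC1=C[Mg]OC1 | intermediate
3 | (Z)-3-iodo-2-methylprop-2-en-1-ol (I cis to CH2OH) | OC/C(C)=C\I | intermediate
4 | (Z)-3-iodo-2-methylprop-2-enal | O=C/C(C)=C\I | intermediate
5 | (Z)-1-iodo-2-methylbuta-1,3-diene (I cis to vinyl) | C=C/C(C)=C\I | intermediate
6 | (Z)-3-methylpent-2-en-4-yn-1-ol | C#C/C(C)=C\CO | starting material
7 | TBS ether of 6 | C#C/C(C)=C\CO[Si](C)(C)C(C)(C)C | intermediate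
8 | (Z)-tert-butyl(dimethyl)[(3-methylpenta-2,4-dien-1-yl)oxy]silane | C=C/C(C)=C\CO[Si](C)(C)C(C)(C)C | intermediate
9 | B-alkyl-9-BBN from 8 (boron on C6) | CC(C)(C)[Si](C)(C)OC/C=C(/C)CCB1C2CCCC1CCC2 | intermediate
10 | (2Z,6Z)-3,7-dimethylnona-2,6,8-trien-1-yl TBS ether (C2–C10) | CC(C)(C)[Si](C)(C)OC/C=C(/C)CC/C=C(/C)C=C | intermediate
11 | B-alkyl-9-BBN from 10 (boron on C10) | CC(C)(C)[Si](C)(C)OC/C=C(/C)CC/C=C(/C)CCB1C2CCCC1CCC2 | intermediate
12 | (2Z,6Z,10Z)-12-(TBSO)-2,6,10-trimethyldodeca-2,6,10-trien-1-ol (C2–C13) | CC(C)(C)[Si](C)(C)OC/C=C(/C)CC/C=C(/C)CC/C=C(/C)CO | intermediate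
13 | (2Z,6Z,10Z)-12-(TBSO)-2,6,10-trimethyldodeca-2,6,10-trienal | CC(C)(C)[Si](C)(C)OC/C=C(/C)CC/C=C(/C)CC/C=C(/C)C=O | intermediate
14 | α-methylene-γ-butyrolactone | C=C1CCOC1=O | starting material
15 | 3-bromo-3-(bromomethyl)oxolan-2-one (racemic) | BrCC1(Br)CCOC1=O | intermediate
16 | 3-(bromomethyl)furan-2(5H)-one | BrCC1=CCOC1=O | intermediate
17 | 3-[(phenylsulfonyl)methyl]furan-2(5H)-one | O=C1OCC=C1CS(=O)(=O)c1ccccc1 | intermediate
18 | 2-(TBSO)-3-[(phenylsulfonyl)methyl]furan | CC(C)(C)[Si](C)(C)Oc1occc1CS(=O)(=O)c1ccccc1 | intermediate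
19 | O13-trichlorosilyl ether of 20 | CC(C)(C)[Si](C)(C)OC/C=C(/C)CC/C=C(/C)CC/C=C(/C)[C@H](O[Si](Cl)(Cl)Cl)[C@@H]1OC(=O)C(CS(=O)(=O)c2ccccc2)=C1 | intermediate
20 | (13S,14R)-anti aldol, all-Z, C2–OTBS, α-(phenylsulfonylmethyl)butenolide | CC(C)(C)[Si](C)(C)OC/C=C(/C)CC/C=C(/C)CC/C=C(/C)[C@H](O)[C@@H]1OC(=O)C(CS(=O)(=O)c2ccccc2)=C1 | intermediate
21 | 13-acetate of 20 | CC(C)(C)[Si](C)(C)OC/C=C(/C)CC/C=C(/C)CC/C=C(/C)[C@H](OC(C)=O)[C@@H]1OC(=O)C(CS(=O)(=O)c2ccccc2)=C1 | intermediate
22 | (3Z,7Z,11Z,13S,14R) C2 allylic alcohol | OC/C=C(/C)CC/C=C(/C)CC/C=C(/C)[C@H](OC(C)=O)[C@@H]1OC(=O)C(CS(=O)(=O)c2ccccc2)=C1 | intermediate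
23 | (3S,4R,13S,14R) 3,4-epoxy alcohol | OC[C@@H]1O[C@]1(C)CC/C=C(/C)CC/C=C(/C)[C@H](OC(C)=O)[C@@H]2OC(=O)C(CS(=O)(=O)c3ccccc3)=C2 | intermediate
24 | (3S,4S,13S,14R) 2,3-diol 4,13-diacetate | OC[C@H](O)[C@@](C)(OC(C)=O)CC/C=C(/C)CC/C=C(/C)[C@H](OC(C)=O)[C@@H]1OC(=O)C(CS(=O)(=O)c2ccccc2)=C1 | intermediate
25 | C2 iodide of 24 | IC[C@H](O)[C@@](C)(OC(C)=O)CC/C=C(/C)CC/C=C(/C)[C@H](OC(C)=O)[C@@H]1OC(=O)C(CS(=O)(=O)c2ccccc2)=C1 | intermediate
26 | CNP0127975.1, (1R,3S,4S,7Z,11Z,13S,14R) | C=C1C(=O)O[C@@H]2[C@@H]1C[C@H](O)[C@@](C)(OC(C)=O)CC/C=C(/C)CC/C=C(/C)[C@@H]2OC(C)=O | target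

**Total step count:** 17.
**Longest linear sequence:** 12 steps (steps 1, 2, 5, 6, 7, 11, 12, 13, 14, 15, 16, 17).

## Steps most likely to fail

**Step 17 (ring closure).** This is the weakest step of the route. The C2 radical is a 6-heptenyl radical. Its 6-exo attack on C7=C8 and the 1,5-hydrogen shift from C6 have rates comparable to, or higher than, a 14-membered closure onto a β-substituted acceptor. Liberated sulfinic acid can also add to the new methylene lactone.

The fallback gives up radicals and closes the same bond in the biosynthetic polarity. It sets out from 24. Mitsunobu cyclodehydration (PPh3, DIAD) activates the primary hydroxyl and gives the terminal C2–C3 epoxide F1 with C3 retained. Pd(PPh3)4 with indium monoiodide (monovalent indium) then converts the allyl sulfone by reductive transmetalation into the allylindium species F2. F2 ignores isolated alkenes and opens the glycidyl-type epoxide at C2 through its γ-carbon C1, anti to the C14 side chain. The fallback comes back to the route at 26.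

**Step 11 (vinylogous aldol).** The Z-enal may isomerise under Lewis acid. The 3-substituted silyloxyfuran may also erode the anti/syn ratio or the ee.

The fallback replaces asymmetric catalysis by resolution. It sets out from 13 and 18. A fluoride-triggered (catalytic Bu4NF, −78 °C), erythro-selective vinylogous aldol gives 20 together with its enantiomer ent-20 F3. Lipase-catalysed acetylation with vinyl acetate then acylates only the (13S) alcohol and leaves F3 behind. The fallback comes back to the route at 21.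

**Step 15 (acetolysis).** Partial SN1 character at C4 can give loss of stereochemistry or allylic alcohol. Acetyl migration from O4 to the free O3 or O2 can also occur on titanium.

The fallback changes the order so that no free diol is ever present. It sets out from 23, which is first converted with PPh3/I2/imidazole into the epoxy iodide F4. Brønsted-acid acetolysis (AcOH, CH2Cl2) of F4 is then steered to C4 by the electron-poor CH2I neighbour. This gives the iodohydrin acetate directly, and the fallback comes back to the route at 25.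

## Further compounds
F1 | step 17 | terminal C2–C3 epoxide with C4–OAc (from 24) | C1O[C@@H]1[C@@](C)(OC(C)=O)CC/C=C(/C)CC/C=C(/C)[C@H](OC(C)=O)[C@@H]2OC(=O)C(CS(=O)(=O)c3ccccc3)=C2
F2 | step 17 | allylindium iodide benzenesulfinate derived from F1 (In on C17) | C1O[C@@H]1[C@@](C)(OC(C)=O)CC/C=C(/C)CC/C=C(/C)[C@H](OC(C)=O)[C@@H]2OC(=O)C(C[In](I)OS(=O)c3ccccc3)=C2
F3 | step 11 | ent-20, (13R,14S)-anti aldol | CC(C)(C)[Si](C)(C)OC/C=C(/C)CC/C=C(/C)CC/C=C(/C)[C@@H](O)[C@H]1OC(=O)C(CS(=O)(=O)c2ccccc2)=C1
F4 | step 15 | epoxy iodide from 23 | IC[C@@H]1O[C@]1(C)CC/C=C(/C)CC/C=C(/C)[C@H](OC(C)=O)[C@@H]2OC(=O)C(CS(=O)(=O)c3ccccc3)=C2
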